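Carry 10.4 %: in the elm flask at its last reading, this is the complex with three exchanged held per starting complex consumed, both as fractions of the charge. Call it the arrival share, or selectivity in the usual word.

| flask | starting complex | incoming ligand | remark | time |
|---|---|---|---|---|
| elm | 0.30 M | 0.60 M | the very flask that is asked about, followed so far |  |
| birch | 0.30 M | 0.90 M | run made earlier |  |
| flask | 0.30 M | 0.600 M |  | 2.0 h |

- elm (time / min: complex with three exchanged / %, starting complex / %): 4.00: 0, 81; 8.00: 2, 63; 15.0: 5, 48; 25.0: 6, 34; 50.0: 8, 23
- birch (time / min: complex with three exchanged / %, starting complex / %): 15.0: 12, 32; 30.0: 14, 17; 50.0: 10, 9; 60.0: 12, 7; 80.0: 11, 4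

(standard deviation of a reading: 1.5 percentage points)

* equivalents of incoming ligand to starting complex, everything else as given, that leave most complex with three exchanged at 2.0 h
* the amount of complex with three exchanged then, in percent of the starting complex charged
* the amount of complex with three exchanged with the amounts as given



Set the zero of the scale at a share of one, where each starting complex consumed arrives at three exchanged, and see how far below it elm stands. Now doubt the figure, since it rests on one reading with a scatter of 1.5 percentage points. Check it at 15.0 min: the share reads 9.62 %, so treat it as flat in elm. Yield is share times conversion, and conversion cannot pass one, so with a flat share expect the asked flask between the 8 % last read in elm and 10.4 %.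

But birch objects. Its share reads 17.6 % at 15.0 min and 11.5 % at 80.0 min, so a flat share is not guaranteed. Concede this, stay off the upper end and commit to the middle, 9.19 %, as my estimate. At their last readings, the birch share stands above the elm share, though the gap of 1.1 points is small against the scatter. So take 11.5 % at 3.00 equivalents, the birch charge, as my estimate of the best case.

The forecast gives 10 % for the asked flask, a little above my figure, and 12 % at 3 equiv, adding “This is poorly constrained”.

The flask gives 8.13 %, and the most is 11.6 % at 3.23 equiv, so the forecast held.

    starting complex + incoming ligand → leaving ligand + complex with one exchanged (k = 0.00180 L mol⁻¹ s⁻¹)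
    complex with one exchanged + incoming ligand → leaving ligand + complex with two exchanged (k = 0.00490 L mol⁻¹ s⁻¹)
    complex with two exchanged + incoming ligand → leaving ligand + complex with three exchanged (k = 0.00280 L mol⁻¹ s⁻¹)
    complex with three exchanged + incoming ligand ⇌ leaving ligand + complex with four exchanged (K = 3.60, k = 0.00100 L mol⁻¹ s⁻¹)
    complex with two exchanged → side product (k = 0.00410 s⁻¹)

At 2.0 h, 12 % of the starting complex remains in the asked flask. The elm share times the 88.0 % consumed gives 9.15 %, against the 8.13 % found. In the flask at the best equivalents, 0.855 % of the starting complex remains, and the birch share times the part consumed gives 11.4 %, against 11.6 %.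

(Readings and results are calculated with made-up constants; scatter was added.)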